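## Retrosynthetic overview

1. Late stage: the four acetates and the C12–C16 side chain are added to a C12 lactol. C12 is set by CBS reduction, C13 by hydroxyl-directed epoxidation and selenoxide elimination, the C8 carbinol comes from an 8(17)-alkene, and the 6β-alcohol from a 6-ketone.
2. Key disconnection: C5–C10 and C6–C7 are cut together, which unravels rings A and B of tricyclic ketol 14 to the monocyclic formyl butenolide 12.
3. Enabling feature: ring B carries oxygen on C6 and C8 flanking C7 (aldol retron), C10 is quaternary and β to C8 (Michael retron), and C10 and C9 carry the oxidised carbons C20 and C11. Tying these as a temporary butenolide (C11(=O)–O–C20 with C9=C10 inside, acetyl C8/C7 on C9) makes C10 a doubly activated acceptor.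
4. Ring order forward: temporary γ-lactone (step 7), then ring A by Michael addition and ring B by aldol addition (both step 9); the lactone is opened in step 12.
5. Precursor 12 has one stereocentre (C3, CBS reduction) and is built from 2,2-dimethylpent-4-enal, a bromoethyl dioxolane, formaldehyde and an acetylketene source.

Key step: step 9

Remark: labdane numbering (C1–C20) and α/β in the steroid sense (C20 on C10 = β) are used for all intermediates; C6 in 14 and 15 is drawn as expected and C12 in 21 is left open, because both centres are re-set later.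

## Route

Step 1
Reactants: 1 2,2-dimethylpent-4-enal; 2 2-(2-bromoethyl)-1,3-dioxolane
Product: 3 rac-1-(1,3-dioxolan-2-yl)-4,4-dimethylhept-6-en-3-ol
Conditions: 2, Mg, THF, ≤25 °C; then 1, −20 → 0 °C; aq. NH4Cl
Reagents that add atoms: none
Why: Grignard addition to a non-enolisable α-quaternary aldehyde joins C2 to C3 cleanly, and the carbinol is left racemic because C3 is set in step 3.

Step 2
Reactants: 3 rac-1-(1,3-dioxolan-2-yl)-4,4-dimethylhept-6-en-3-ol
Product: 4 1-(1,3-dioxolan-2-yl)-4,4-dimethylhept-6-en-3-one
Conditions: Dess–Martin periodinane, NaHCO3, CH2Cl2, 0 → 23 °C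
Reagents that add atoms: none
Why: Dess–Martin oxidation of the hindered secondary alcohol under bicarbonate buffer leaves the dioxolane and the terminal alkene untouched.

Step 3
Reactants: 4 1-(1,3-dioxolan-2-yl)-4,4-dimethylhept-6-en-3-one
Product: 5 (3R)-1-(1,3-dioxolan-2-yl)-4,4-dimethylhept-6-en-3-ol
Conditions: (S)-2-methyl-CBS-oxazaborolidine (0.2 equiv), catecholborane, toluene, −78 → −30 °C; aq. NaOH work-up
Reagents that add atoms: none
Why: Corey–Bakshi–Shibata reduction with the tert-alkyl carbon C4 as the large and the CH2 chain as the small group should give the (R)-alcohol (C3) with the (S)-catalyst, and catecholborane does not hydroborate the alkene at this temperature.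

Step 4
Reactants: 5 (3R)-1-(1,3-dioxolan-2-yl)-4,4-dimethylhept-6-en-3-ol
Product: 6 tert-butyl{[(3R)-1-(1,3-dioxolan-2-yl)-4,4-dimethylhept-6-en-3-yl]oxy}dimethylsilane
Conditions: TBSOTf (1.1 equiv), 2,6-lutidine, CH2Cl2, −78 °C; MeOH quench
Reagents that add atoms: tert-butyldimethylsilyl triflate, CC(C)(C)[Si](C)(C)OS(=O)(=O)C(F)(F)F
Why: Silyl triflate silylation of the neopentyl-type alcohol at −78 °C is much faster than activation of the dioxolane.

Step 5
Reactants: 6 tert-butyl{[(3R)-1-(1,3-dioxolan-2-yl)-4,4-dimethylhept-6-en-3-yl]oxy}dimethylsilane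
Product: 7 (4R)-4-[(tert-butyldimethylsilyl)oxy]-5,5-dimethyloct-7-enal
Conditions: PPTS (cat.), acetone/H2O, 55 °C
Reagents that add atoms: water, O
Why: Mild acid-catalysed acetal hydrolysis frees the C10 aldehyde while the hindered secondary TBS ether survives.

Step 6
Reactants: 7 (4R)-4-[(tert-butyldimethylsilyl)oxy]-5,5-dimethyloct-7-enal
Product: 8 (5R)-5-[(tert-butyldimethylsilyl)oxy]-1-hydroxy-6,6-dimethylnon-8-en-2-one
Conditions: (CH2O)n, 3-benzyl-5-(2-hydroxyethyl)-4-methylthiazolium chloride (10 mol %), i-Pr2NEt, THF, 60 °C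
Reagents that add atoms: formaldehyde (as paraformaldehyde), C=O
Why: Carbene-catalysed cross-acyloin reaction (hydroxymethylation), in which the Breslow intermediate of the aliphatic aldehyde adds to formaldehyde, gives the hydroxymethyl ketone that holds C10 and C20.

Step 7
Reactants: 8 (5R)-5-[(tert-butyldimethylsilyl)oxy]-1-hydroxy-6,6-dimethylnon-8-en-2-one; 9 2,2,6-trimethyl-4H-1,3-dioxin-4-one
Product: 11 3-acetyl-4-[(3R)-3-[(tert-butyldimethylsilyl)oxy]-4,4-dimethylhept-6-en-1-yl]furan-2(5H)-one, via acetoacetate ester 10 (not isolated)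
Conditions: 9, toluene, 110 °C (− acetone); then Et3N (0.3 equiv), 23 °C
Reagents that add atoms: none
Why: Thermolysis of the dioxinone releases acetylketene, which acylates the primary alcohol, and the acetoacetate of an α-ketol then closes by amine-promoted intramolecular Knoevenagel condensation to the 3-acetylbutenolide, which makes the tetrasubstituted C9=C10 alkene without an intermolecular ketone condensation.

Step 8
Reactants: 11 3-acetyl-4-[(3R)-3-[(tert-butyldimethylsilyl)oxy]-4,4-dimethylhept-6-en-1-yl]furan-2(5H)-one
Product: 12 (4R)-6-(4-acetyl-5-oxo-2,5-dihydrofuran-3-yl)-4-[(tert-butyldimethylsilyl)oxy]-3,3-dimethylhexanal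
Conditions: O3, CH2Cl2, −78 °C (Sudan red 7B end point); then PPh3, −78 → 23 °C
Reagents that add atoms: ozone, [O-][O+]=O
Why: Ozonolysis with reductive work-up cleaves the electron-rich terminal alkene far faster than the electron-poor tetrasubstituted butenolide alkene when the ozone dose is limited by an indicator, giving the C6 aldehyde.

Step 9
Reactants: 12 (4R)-6-(4-acetyl-5-oxo-2,5-dihydrofuran-3-yl)-4-[(tert-butyldimethylsilyl)oxy]-3,3-dimethylhexanal
Product: 14 tricyclic ketol lactone, via Michael adduct 13 (not isolated)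
Conditions: (R)-α,α-diphenylprolinol trimethylsilyl ether (20 mol %), PhCO2H (20 mol %), toluene, 23 °C; then DBU (30 mol %), 0 °C; AcOH quench
Reagents that add atoms: none
Why: The chiral secondary amine converts the C6 aldehyde into an (E)-enamine whose C5 adds to C10 of the 3-acetylbutenolide in a 6-(enolexo)-exo-trig Michael ring closure (ring A, quaternary C10), hydrolysis releases keto-aldehyde 13, and the added amidine then enolises the acetyl methyl C7, which closes ring B by a 6-(enolexo)-exo-trig aldol addition to C6. The closest known reaction types are the amine-catalysed intramolecular Michael addition of formyl-tethered acceptors, enamine additions to tetrasubstituted doubly activated alkenes that create quaternary carbons, and the Michael/aldol order of the Robinson annulation (and of the dimedone synthesis, where a β,β-disubstituted enone is the acceptor). C5 and C10 are controlled by the catalyst, whose diphenyl(silyloxy)methyl arm shields one enamine face (the (R)-enantiomer is chosen from its established sense in intermolecular aldehyde Michael additions), working through a chair in which the butenolide C20 methylene is axial beside the axial C4 methyl while C9 and C6 are equatorial, which is the trans-decalin arrangement; C5 can still equilibrate through the aldehyde toward the trans-fused product. C9 is dictated by the ring system, because the five-membered lactone can only be cis-fused to ring B (C11 and C20 both β, 9α-H), and C6 should form as the equatorial 6α-alcohol, which does not matter since C6 is re-set in steps 11 and 12. The step needs face selectivity at C10 relative to the resident C3 centre and aldol addition without dehydration or retro-Michael opening: the first is left to the catalyst because a silyloxy group next to the gem-dimethyl carbon biases the chair only weakly, the second is secured by a substoichiometric base (buffered by the acidic C9–H), low temperature and an acetic acid quench.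

Step 10
Reactants: 14 tricyclic ketol lactone
Product: 15 8(17)-methylene lactone
Conditions: Zn, CH2Br2, TiCl4, THF (preformed reagent); CH2Cl2, 0 → 23 °C
Reagents that add atoms: dibromomethane, BrCBr
Why: Lombardo methylenation uses a non-basic zinc/titanium methylene reagent that olefinates ketones in the presence of lactones, free hydroxyl groups and acidic α-hydrogens, so C17 is attached at C8 without enolate chemistry at C9.

Step 11
Reactants: 15 8(17)-methylene lactone
Product: 16 6-oxo-8(17)-ene lactone
Conditions: Dess–Martin periodinane, NaHCO3, CH2Cl2, 0 °C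
Reagents that add atoms: none
Why: Dess–Martin oxidation under buffered neutral conditions converts the secondary 6α-alcohol into the ketone, which erases the unwanted C6 configuration without isomerising the β,γ-unsaturated ketone.

Step 12
Reactants: 16 6-oxo-8(17)-ene lactone
Product: 17 11,20-lactol with 6β-hydroxyl
Conditions: i-Bu2AlH (2.2 equiv), CH2Cl2, −78 °C; aq. KNaC4H4O6
Reagents that add atoms: none
Why: Hydride attacks the C6 ketone from the open α face (the β face is shielded by the axial C19 methyl and the C20 methylene) to give the axial 6β-alcohol under steric approach control, and at −78 °C the γ-lactone stops at the lactol, which marks C11 as the aldehyde carbon and frees C20 as an alcohol equivalent.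

Step 13
Reactants: 17 11,20-lactol with 6β-hydroxyl
Product: 19 homologated 12,20-lactol, via methyl enol ether 18 (not isolated)
Conditions: Ph3P(CH2OMe)Cl, KN(SiMe3)2, THF, 0 °C; then 17, 0 → 23 °C; then 1 M aq. HCl, THF, 0 °C
Reagents that add atoms: (methoxymethyl)triphenylphosphonium chloride, COC[P+](c1ccccc1)(c1ccccc1)c1ccccc1.[Cl-]; water, O
Why: Wittig methoxymethylenation of the lactol through its hydroxy-aldehyde form, followed by brief aqueous acid hydrolysis of the enol ether, adds C12 at the aldehyde level, and the new aldehyde closes onto the C20 hydroxyl as a six-membered lactol while the TBS ether and the exocyclic alkene survive.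

Step 14
Reactants: 19 homologated 12,20-lactol; 20 (E)-2-bromobut-2-ene
Product: 21 allylic alcohol triol (C12 epimers)
Conditions: 20 (5 equiv), t-BuLi (10 equiv), Et2O, −78 °C; then 19, THF, −78 → −20 °C; aq. NH4Cl
Reagents that add atoms: none
Why: The alkenyllithium, formed by bromine–lithium exchange with retention of alkene geometry, adds to the aldehyde form of the lactol (the excess absorbs the acidic hydroxyls) and brings in C13–C16; C12 forms unselectively and is corrected in steps 15 and 17.

Step 15
Reactants: 21 allylic alcohol triol (C12 epimers)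
Product: 22 enone 6β,20-diol
Conditions: MnO2, CH2Cl2, 23 °C
Reagents that add atoms: none
Why: MnO2 oxidises only the allylic C12 alcohol and converges both C12 epimers on the α-methyl enone.

Step 16
Reactants: 22 enone 6β,20-diol
Product: 23 enone 6β,20-diacetate
Conditions: Ac2O, DMAP, Et3N, CH2Cl2, 23 → 40 °C
Reagents that add atoms: acetic anhydride, CC(=O)OC(C)=O
Why: DMAP-catalysed acetylation esterifies the primary C20 and the axial secondary C6 hydroxyls (through the open hydroxy-ketone form) and gives a substrate without free hydroxyl groups for the borane reduction.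

Step 17
Reactants: 23 enone 6β,20-diacetate
Product: 24 (12R)-allylic alcohol diacetate
Conditions: (S)-2-methyl-CBS-oxazaborolidine (0.5 equiv), catecholborane, toluene, −78 → −40 °C
Reagents that add atoms: none
Why: Corey–Bakshi–Shibata reduction with the α-branched alkenyl group as the large and the C11 methylene as the small substituent should give the (12R)-alcohol with the (S)-catalyst, and catecholborane at low temperature touches neither the acetates nor the alkenes.

Step 18
Reactants: 24 (12R)-allylic alcohol diacetate
Product: 25 erythro 13,14-epoxy-12-alcohol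
Conditions: VO(acac)2 (5 mol %), t-BuOOH (1.2 equiv), CH2Cl2, 0 °C
Reagents that add atoms: tert-butyl hydroperoxide, CC(C)(C)OO
Why: Vanadium-catalysed hydroxyl-directed epoxidation is erythro-selective for allylic alcohols with a substituent geminal to the carbinol (A(1,2) strain), so oxygen is delivered to the face anti to C11 and C13 receives the configuration of the (12R,13S)-diol; the remote 8(17)-alkene reacts far more slowly.

Step 19
Reactants: 25 erythro 13,14-epoxy-12-alcohol
Product: 26 8α,12-diol epoxide
Conditions: Co(acac)2 (20 mol %), PhSiH3, O2 (1 atm), THF, 23 °C; aq. Na2S2O3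
Reagents that add atoms: dioxygen, O=O
Why: Mukaiyama hydration transfers a hydrogen atom to the only alkene left, and the tertiary C8 radical is oxygenated from the α (equatorial) direction because the β face is blocked by the axial C20 acetoxymethyl and 6β-acetoxy groups, giving the 8α-alcohol with C17 as the axial methyl.

Step 20
Reactants: 26 8α,12-diol epoxide
Product: 27 tetraacetate epoxide
Conditions: Ac2O, DMAP, Et3N, CH2Cl2, 40 °C
Reagents that add atoms: acetic anhydride, CC(=O)OC(C)=O
Why: DMAP-catalysed acetylation on warming esterifies the tertiary C8 and the secondary C12 hydroxyls while the tertiary C13 oxygen is still masked as the epoxide, which is how the C8 tertiary acetate and the free C13 tertiary alcohol of the target are told apart.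

Step 21
Reactants: 27 tetraacetate epoxide
Product: 29 target 3-O-TBS ether, via hydroxy selenide 28 (not isolated)
Conditions: (PhSe)2, NaBH4, EtOH, 23 → 40 °C; then 30 % H2O2, THF, 0 → 23 °C
Reagents that add atoms: none
Why: Phenylselenide opens the trisubstituted epoxide at the less substituted C14 with inversion, and oxidation to the selenoxide followed by syn-elimination toward the C15 methyl (C13 has no hydrogen) gives the tertiary allylic alcohol with the C13–O bond untouched, under a weakly basic medium that hindered acetates tolerate.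

Step 22
Reactants: 29 target 3-O-TBS ether
Product: 30 CNP0292984.1
Conditions: HF·pyridine, pyridine, THF, 0 → 23 °C
Reagents that add atoms: none
Why: Buffered fluoride cleavage of the silyl ether frees the axial 3α-alcohol and leaves the four acetates and the tertiary allylic alcohol intact.

## Compound list

1 | 2,2-dimethylpent-4-enal | C=CCC(C)(C)C=O | starting material
2 | 2-(2-bromoethyl)-1,3-dioxolane | BrCCC1OCCO1 | starting material
3 | rac-1-(1,3-dioxolan-2-yl)-4,4-dimethylhept-6-en-3-ol | C=CCC(C)(C)C(O)CCC1OCCO1 | intermediate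
4 | 1-(1,3-dioxolan-2-yl)-4,4-dimethylhept-6-en-3-one | C=CCC(C)(C)C(=O)CCC1OCCO1 | intermediate
5 | (3R)-1-(1,3-dioxolan-2-yl)-4,4-dimethylhept-6-en-3-ol | C=CCC(C)(C)[C@H](O)CCC1OCCO1 | intermediate
6 | tert-butyl{[(3R)-1-(1,3-dioxolan-2-yl)-4,4-dimethylhept-6-en-3-yl]oxy}dimethylsilane | C=CCC(C)(C)[C@H](O[Si](C)(C)C(C)(C)C)CCC1OCCO1 | intermediate
7 | (4R)-4-[(tert-butyldimethylsilyl)oxy]-5,5-dimethyloct-7-enal | C=CCC(C)(C)[C@H](O[Si](C)(C)C(C)(C)C)CCC=O | intermediate
8 | (5R)-5-[(tert-butyldimethylsilyl)oxy]-1-hydroxy-6,6-dimethylnon-8-en-2-one | C=CCC(C)(C)[C@H](O[Si](C)(C)C(C)(C)C)CCC(=O)CO | intermediate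
9 | 2,2,6-trimethyl-4H-1,3-dioxin-4-one | CC1=CC(=O)OC(C)(C)O1 | starting material
10 | (5R)-5-[(tert-butyldimethylsilyl)oxy]-6,6-dimethyl-2-oxonon-8-en-1-yl 3-oxobutanoate (not isolated) | C=CCC(C)(C)[C@H](O[Si](C)(C)C(C)(C)C)CCC(=O)COC(=O)CC(C)=O | intermediate
11 | 3-acetyl-4-[(3R)-3-[(tert-butyldimethylsilyl)oxy]-4,4-dimethylhept-6-en-1-yl]furan-2(5H)-one | C=CCC(C)(C)[C@H](O[Si](C)(C)C(C)(C)C)CCC1=C(C(C)=O)C(=O)OC1 | intermediate
12 | (4R)-6-(4-acetyl-5-oxo-2,5-dihydrofuran-3-yl)-4-[(tert-butyldimethylsilyl)oxy]-3,3-dimethylhexanal | O=CCC(C)(C)[C@H](O[Si](C)(C)C(C)(C)C)CCC1=C(C(C)=O)C(=O)OC1 | intermediate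
13 | Michael adduct (not isolated): ring A closed, C5 carrying the C6 formyl group (5α-H), C10 the spiro carbon of the γ-lactone C20–O–C11(=O)–C9, acetyl (C8, C7) on C9, 3α-OTBS; in equilibrium with its cyclic hemiacetal | O=C3[C@@H](C(C)=O)[C@@]2(CO3)CC[C@@H](O[Si](C)(C)C(C)(C)C)C(C)(C)[C@@H]2C=O | intermediate
14 | tricyclic ketol lactone: trans-decalin (5α-H, 9α-H) with 3α-OTBS, 4,4-dimethyl, 6α-OH, 8-oxo and the cis-fused 11,20-γ-lactone on the β face | O=C3[C@@H]1[C@@]2(CO3)CC[C@@H](O[Si](C)(C)C(C)(C)C)C(C)(C)[C@@H]2[C@@H](O)CC1=O | intermediate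
15 | 8(17)-methylene lactone: as 14 with C8=CH2 in place of the ketone (6α-OH) | O=C3[C@@H]1[C@@]2(CO3)CC[C@@H](O[Si](C)(C)C(C)(C)C)C(C)(C)[C@@H]2[C@@H](O)CC1=C | intermediate
16 | 6-oxo-8(17)-ene 11,20-lactone | O=C3[C@@H]1[C@@]2(CO3)CC[C@@H](O[Si](C)(C)C(C)(C)C)C(C)(C)[C@@H]2C(=O)CC1=C | intermediate
17 | 11,20-lactol (C11 hemiacetal, anomers) with 6β-OH and 8(17)-ene | OC3[C@@H]1[C@@]2(CO3)CC[C@@H](O[Si](C)(C)C(C)(C)C)C(C)(C)[C@@H]2[C@H](O)CC1=C | intermediate
18 | methyl enol ether C11=C12–OMe (E/Z, not isolated) with free 20-OH and 6β-OH | COC=C[C@@H]1[C@@]2(CO)CC[C@@H](O[Si](C)(C)C(C)(C)C)C(C)(C)[C@@H]2[C@H](O)CC1=C | intermediate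
19 | 12,20-lactol (six-membered hemiacetal C12(OH)–O–C20, anomers) with 6β-OH and 8(17)-ene | OC3C[C@@H]1[C@@]2(CO3)CC[C@@H](O[Si](C)(C)C(C)(C)C)C(C)(C)[C@@H]2[C@H](O)CC1=C | intermediate
20 | (E)-2-bromobut-2-ene | C/C=C(\C)Br | starting material
21 | 6β,12,20-triol (C12 epimers) with the (13E)-but-2-en-2-yl group on C12 and 8(17)-ene | C/C=C(\C)C(O)C[C@@H]1[C@@]2(CO)CC[C@@H](O[Si](C)(C)C(C)(C)C)C(C)(C)[C@@H]2[C@H](O)CC1=C | intermediate
22 | 12-oxo-(13E)-ene enone 6β,20-diol | C/C=C(\C)C(=O)C[C@@H]1[C@@]2(CO)CC[C@@H](O[Si](C)(C)C(C)(C)C)C(C)(C)[C@@H]2[C@H](O)CC1=C | intermediate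
23 | enone 6β,20-diacetate | C/C=C(\C)C(=O)C[C@@H]1[C@@]2(COC(C)=O)CC[C@@H](O[Si](C)(C)C(C)(C)C)C(C)(C)[C@@H]2[C@H](OC(C)=O)CC1=C | intermediate
24 | (12R)-allylic alcohol 6β,20-diacetate | C/C=C(\C)[C@@H](C[C@@H]1[C@@]2(COC(C)=O)CC[C@@H](O[Si](C)(C)C(C)(C)C)C(C)(C)[C@@H]2[C@H](OC(C)=O)CC1=C)O | intermediate
25 | (12R)-12-hydroxy-13,14-epoxide (trans-epoxide, oxygen anti to C11, C13 configured as in the target) 6β,20-diacetate, 8(17)-ene | C[C@H]4O[C@]4(C)[C@@H](C[C@@H]1[C@@]2(COC(C)=O)CC[C@@H](O[Si](C)(C)C(C)(C)C)C(C)(C)[C@@H]2[C@H](OC(C)=O)CC1=C)O | intermediate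
26 | 8α,12-diol epoxide (8α-OH, 8β-CH3) 6β,20-diacetate | C[C@H]4O[C@]4(C)[C@@H](C[C@@H]1[C@@]2(COC(C)=O)CC[C@@H](O[Si](C)(C)C(C)(C)C)C(C)(C)[C@@H]2[C@H](OC(C)=O)C[C@@]1(C)O)O | intermediate
27 | 6β,8α,12,20-tetraacetate 13,14-epoxide | C[C@H]4O[C@]4(C)[C@@H](C[C@@H]1[C@@]2(COC(C)=O)CC[C@@H](O[Si](C)(C)C(C)(C)C)C(C)(C)[C@@H]2[C@H](OC(C)=O)C[C@@]1(C)OC(C)=O)OC(C)=O | intermediate
28 | 13-hydroxy-14-(phenylselanyl) tetraacetate (not isolated; C14 inverted) | C[C@H]([Se]c1ccccc1)[C@](C)(O)[C@@H](C[C@@H]1[C@@]2(COC(C)=O)CC[C@@H](O[Si](C)(C)C(C)(C)C)C(C)(C)[C@@H]2[C@H](OC(C)=O)C[C@@]1(C)OC(C)=O)OC(C)=O | intermediate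
29 | 3-O-TBS ether of the target ((12R,13S), 13-OH free, 14-ene) | C=C[C@](C)(O)[C@@H](C[C@@H]1[C@@]2(COC(C)=O)CC[C@@H](O[Si](C)(C)C(C)(C)C)C(C)(C)[C@@H]2[C@H](OC(C)=O)C[C@@]1(C)OC(C)=O)OC(C)=O | intermediate
30 | CNP0292984.1: 6β,8α,12R,20-tetraacetoxylabd-14-ene-3α,13S-diol | C=C[C@](C)(O)[C@@H](C[C@@H]1[C@@]2(COC(C)=O)CC[C@@H](O)C(C)(C)[C@@H]2[C@H](OC(C)=O)C[C@@]1(C)OC(C)=O)OC(C)=O | target

## Step count and risks

Total step count: 22. Longest linear sequence: 22 steps (1 → 30); 2, 9 and 20 are commercial and enter directly.

Most likely to fail, step 9: the chiral amine may give poor face selectivity at C10 against the resident C3 centre, the hindered C5–C10 bond may form slowly, and the base stage may dehydrate the ketol or open the adduct by retro-Michael cleavage. The fallback sets out from 12 and uses a stoichiometric chiral enamine with each bond formed in its own operation. Condensation of 12 with (R)-2-(methoxymethyl)pyrrolidine (4 Å sieves, benzene, 23 °C) would give the preformed (E)-enamine F1. Gentle warming should bring about the same Michael ring closure under auxiliary control, a known donor/acceptor pairing for such enamines and alkylidene 1,3-dicarbonyl compounds. Hydrolysis with aqueous acetic acid would release 13, which would now be isolated (largely as its hemiacetal) and freed from its C10 epimer by chromatography. The aldol ring closure would then be run on pure 13 with a catalytic amount of DBU at 0 °C, and the route is rejoined at 14.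

Second, step 10: the β-keto lactone may form a titanium enolate through its acidic C9–H and stall, or the β-hydroxy ketone may dehydrate under the Lewis acidic reagent. The fallback sets out from 14 and uses the C9–H acidity instead of fighting it. Selective deprotonation (KN(SiMe3)2, 1.0 equiv, THF, −78 °C) and O-triflation with PhNTf2 would give the enol triflate F2. Iron-catalysed cross-coupling with MeMgBr (Fe(acac)3, THF/NMP, −30 °C; one extra equivalent for the C6 hydroxyl) would install C17 and give the conjugated 8-methyl-8(9)-ene lactone F3. Deprotonation with LiN(i-Pr)2 at the C17 methyl (cis to the lactone carbonyl) and kinetic α-protonation of the dienolate with acetic acid at −78 °C would deconjugate the alkene and return the route at 15.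

Third, step 6: formaldehyde may oligomerise under carbene catalysis (formose-type self-condensation), or 7 may undergo homo-acyloin coupling faster than the cross reaction. The fallback sets out from 7 and builds the ketol by stepwise organometallic chemistry. Addition of (4-methoxybenzyloxy)methyllithium (from Bu3SnCH2OPMB and n-BuLi, THF, −78 °C) would give the carbinol F4. Dess–Martin oxidation would give the protected ketol F5, and oxidative removal of the 4-methoxybenzyl group with DDQ (CH2Cl2, pH 7 buffer) would return the route at 8.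

## Further compounds

F1 | step 9 | (E)-enamine of 12 with (R)-2-(methoxymethyl)pyrrolidine | COC[C@H]1CCCN1/C=C/C(C)(C)[C@H](O[Si](C)(C)C(C)(C)C)CCC2=C(C(C)=O)C(=O)OC2
F2 | step 10 | enol triflate of 14 (C8–OTf, C8=C9, 6α-OH) | O=C3C=1[C@@]2(CO3)CC[C@@H](O[Si](C)(C)C(C)(C)C)C(C)(C)[C@@H]2[C@@H](O)CC=1OS(=O)(=O)C(F)(F)F
F3 | step 10 | 8-methyl-8(9)-ene 11,20-lactone (6α-OH) | O=C3C=1[C@@]2(CO3)CC[C@@H](O[Si](C)(C)C(C)(C)C)C(C)(C)[C@@H]2[C@@H](O)CC=1C
F4 | step 6 | (5R)-5-[(tert-butyldimethylsilyl)oxy]-1-[(4-methoxybenzyl)oxy]-6,6-dimethylnon-8-en-2-ol (C2 epimers) | C=CCC(C)(C)[C@H](O[Si](C)(C)C(C)(C)C)CCC(O)COCc1ccc(OC)cc1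
F5 | step 6 | (5R)-5-[(tert-butyldimethylsilyl)oxy]-1-[(4-methoxybenzyl)oxy]-6,6-dimethylnon-8-en-2-one | C=CCC(C)(C)[C@H](O[Si](C)(C)C(C)(C)C)CCC(=O)COCc1ccc(OC)cc1
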